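## Structural features

The target joins a C15 bicyclic sesquiterpene unit through its C11 methylene, as an alkyl aryl ether, to O7 of a coumarin. In drimane numbering, ring A (C1–C5, C10) is a cyclohexanone with the C3 carbonyl beside the C4 gem-dimethyl carbon. Ring B (C5–C10) is a cyclohexene whose trisubstituted C7=C8 alkene carries the C8 methyl. The rings share the C5–C10 bond and are cis-fused: H5, the angular C10 methyl and H9 lie on one face, so the C11H2–OAr arm is trans to the angular methyl. The three stereocentres C5, C10 (quaternary) and C9 are contiguous, with absolute configuration (5S,9R,10S). Fragile points are the coumarin lactone (hydroxide, hydride, organometallics), the C7=C8 alkene (it can migrate to C8=C9 under acid once C9 bears hydrogen) and the C3 ketone, which must stay masked through hydride, ylide and borane steps. The real difficulty is the crowded C4–C5–C10 row (quaternary carbon, ring-fusion methine, quaternary carbon) in the cis sense as one enantiomer, followed by C9 next to C10. The key step uses the fact that C3 is 1,4 to C10 and C4 is bonded to C5, so ring A is the cycloadduct of a 2-silyloxydiene (C1–C4) with a C5=C10 dienophile; ring B, with the C8 methyl on an alkene and a carbonyl at C9, is the untouched half of a 2,6-dimethylquinone.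

## Logic of the disconnections

**14 ⇒ 13.** The C3 carbonyl is traced back to the C2=C3 silyl enol ether (O–Si bond; C2–H is made going forward). The ketone would not survive the hydride, ylide and borane steps, and the enol ether is the form in which ring A is born, so no protecting-group step is added. The forward step must be a desilylation that spares the lactone and the aryl ether.

**13 ⇒ 11 + 12.** The C11–O(aryl) bond is cut. This brings the base-sensitive lactone in last and makes the route convergent, with 12 purchased and 11 a plain primary alcohol. The forward step must etherify a β-branched, homoallylic primary alcohol under neutral conditions without elimination towards C9.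

**11 ⇒ 9 (through 10).** The C11–O and C9–H bonds are removed, the retron of an anti-Markovnikov hydration of an exocyclic alkene. C9 stops being a stereocentre and becomes a facial-selectivity problem on 9. The forward step must select the exocyclic alkene over the two ring alkenes and deliver hydrogen to C9 on the face of the angular methyl.

**9 ⇒ 8.** The C9=C11 bond is cut to a C9 ketone and a one-carbon ylide. This leaves 8 with only C5 and C10 as stereocentres. The forward step must methylenate a ketone flanked by a quaternary carbon and a substituted alkene.

**8 ⇒ 6 (through 7).** A C6–H bond is exchanged for C6–OAc. The C6 oxygen is the price of using a quinone; being γ to the C9 carbonyl it can be expelled by electron transfer. The forward step must end with the alkene at C7=C8 and leave the enol ether untouched.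

**6 ⇒ 5 ⇒ 4.** The acetyl C–O bond and then the C6–H bond are removed, returning to the C6 carbonyl of 4. This reaches the direct cycloadduct. The forward steps must reduce C6 and not C9, in the 1,2 sense, without epimerising C5.

**4 ⇒ 2 + 3.** The C4–C5 and C1–C10 bonds are cut, opening ring A. This removes both ring-fusion stereocentres and the most crowded bond in one operation and leaves a purchased symmetric quinone and a six-carbon diene. The forward step must be a regioselective, face-selective [4+2] addition with a diene whose reacting terminus is fully substituted.

**2 ⇒ 1.** The O–Si bond is cut, giving a purchased enone that can enolise only at the isopropyl methine. The forward step is an O-silylation that must not polymerise the vinyl ketone.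

## Other disconnections considered

**Alternative 1:** The cut removes the angular methyl (C10–CH3) and C11 (C9–C11) together, leaving the bicyclic enone A1 with C9=C10 conjugated to a C8 ketone. In the forward step Me2CuLi would add methyl to C10 and the resulting enolate would be trapped at C9 by monomeric formaldehyde, giving the cis-fused hydroxymethyl ketone A2; no ring closes.
- In its favour: the electrophile enters anti to the methyl just delivered, which is exactly the trans relation of the C10 methyl and C11 required. On the C9/C10 relationship this alternative is better founded than the chosen plan, which relies on a late substrate-controlled hydroboration. It also avoids a hindered cycloaddition.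
- Against it: the step creates no absolute configuration, so A1 must already carry C5 (and C3) enantioenriched. Cuprate addition to a fully substituted ring-fusion β-carbon is slow, and its facial course relative to H5 rests on the existing centres. Formaldehyde trapping of a hindered enolate can suffer oligomerisation, double addition and dehydration to the α-methylene ketone.
- Comparison: the C8 methyl and the C7=C8 alkene must still be built from the C8 ketone (enol triflate towards C7, methyl coupling) and C3 must be deprotected and oxidised; with a Birch-based entry to A1 the count would be clearly above nine. The chosen plan gets the C8 methyl, the alkene and two stereocentres from purchased materials in one catalytic step. On cis fusion the two plans are equal.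

**Alternative 2:** Only C4–C5 is cut, leading to the prochiral 4,4-disubstituted cyclohexadienone A3 that carries the enol silane on a two-carbon tether. In the forward step a confined chiral BINOL-derived imidodiphosphorimidate acid, acting as a silylium-type Lewis acid, would promote intramolecular Mukaiyama–Michael addition of C4 to C5 of one enantiotopic enone arm, giving the cis-fused diketone A4.
- In its favour: the most crowded bond forms intramolecularly, the tether enforces cis fusion, C10 becomes stereogenic by desymmetrisation and the C3 ketone arrives free. There is no regiochemical question at all, which is better than the chosen plan; on ring fusion the plans are equal.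
- Against it: A4 has neither the C8 methyl nor C11, and ring B arrives as a C7 enone. A hydroxymethyl equivalent would have to be added at C9 beside quaternary C10, C8 methylated and the C7 oxygen removed with the alkene placed at C7=C8, all beside a competing C3 ketone. The C9 centre again depends on facial approach. A3 needs a dearomatisation-based synthesis of its own.
- Comparison: mechanistically it exchanges a cycloaddition for a stepwise ionic closure governed by ion pairing, for which a tetrasubstituted enol silane forming a quaternary carbon is a demanding case. A count of twelve or more steps is likely, against nine.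

**Alternative 3:** The cut is at C5–C6 and C9–C10, so ring B is formed. In the forward step a protonated chiral oxazaborolidine would catalyse endo [4+2] addition of the silyloxydiene A5 to the C5=C10 bond of the cross-conjugated dienone A6, giving A7.
- In its favour: C5, C10 and C9 would be set in one step, C9 with its oxygenated carbon already attached and trans to the methyl by the endo rule and the (E)-diene geometry. This is better than the chosen plan for C9. The C7 silyl enol ether fixes the later C7=C8 alkene (triflate, reduction), and the diene polarity matches the dienophile (unsubstituted terminus to the β-carbon C5), which is at least equal to the chosen plan.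
- Against it: A6 is a poor dienophile. Its carbonyl is part of a vinylogous ester, the reacting alkene is trisubstituted, C5 is neopentyl and C10 becomes quaternary. The only α-C–H available for organised catalyst binding lies on the vinylogous-ester side that should not react.
- Comparison: afterwards ring A has the wrong oxidation pattern (C1 carbonyl to remove, C3 to unveil by reduction, transposition and conjugate reduction), the C7 oxygen must go and the benzyl ether must be cleaved before etherification. Together with the syntheses of A5 and A6 this is well beyond nine steps. The reaction class and its uncertainties are the same as in the chosen plan.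

Key step: step 2

Assumption: the (R)-prolinol-derived cation is taken to expose the face of the reacting double bond that leads to 4; because the gem-dimethyl diene forces a regiochemistry outside the usual binding pattern, this sense is a prediction, and the (S)-prolinol catalyst, made the same way, would be used if the antipode formed.

Assumption: the C6 carbinol configuration in 5 and 6 (drawn as expected from convex-face hydride attack) and the C8 configuration in 7 are immaterial, since both centres are erased in step 5.

## Route

**Step 1**
Reactants: 1 4-methylpent-1-en-3-one
Product: 2 4-methyl-3-(triisopropylsilyloxy)penta-1,3-diene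
Conditions: TIPSOTf, Et3N, CH2Cl2, 0 °C to rt
Reagents that add atoms: triisopropylsilyl trifluoromethanesulfonate, CC(C)[Si](C(C)C)(C(C)C)OS(=O)(=O)C(F)(F)F
Why: Soft enolisation with O-silylation: the silyl triflate activates the carbonyl and the amine removes the only enolisable hydrogen (the isopropyl methine), giving the tetrasubstituted silyl enol ether; no stereocentre is formed.

**Step 2**
Reactants: 2 4-methyl-3-(triisopropylsilyloxy)penta-1,3-diene; 3 2,6-dimethyl-1,4-benzoquinone
Product: 4 (4aR,8aS)-2,5,5,8a-tetramethyl-6-(triisopropylsilyloxy)-4a,5,8,8a-tetrahydronaphthalene-1,4-dione (cis-fused enedione; H5 and the C10 methyl on one face)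
Conditions: (R)-3,3-diphenyl-1-(o-tolyl)tetrahydro-1H,3H-pyrrolo[1,2-c][1,3,2]oxazaborole (from (R)-α,α-diphenylprolinol and tri-o-tolylboroxine) + HNTf2, 20 mol% each, CH2Cl2, −78 to −40 °C; pH 7 phosphate buffer
Reagents that add atoms: none
Why: Diels–Alder reaction: the cationic boron Lewis acid binds a quinone carbonyl, lowers the enedione LUMO and lets the electron-rich diene add across one methyl-bearing double bond in a concerted but strongly asynchronous [4+2] event, C4–C5 leading and C1–C10 completing ring A (in the stepwise limit a Mukaiyama–Michael addition followed by 6-endo-trig enolate closure, which gives the same adduct). The closest known reaction types are the oxazaborolidinium-catalysed enantioselective cycloadditions of 2-silyloxydienes to dialkyl-1,4-benzoquinones and the AlBr3/AlMe3-promoted cycloadditions of gem-dialkyl 2-silyloxydienes to 2-methylcycloalkenones. Ring A closes as a six-membered carbocycle by intermolecular suprafacial–suprafacial cycloaddition, both new σ bonds arising on one face of each partner. Regiochemistry: the fully substituted, most nucleophilic terminus C4 can bond only to the hydrogen-bearing C5, which is β to the methyl-flanked C9 carbonyl and the least hindered, intrinsically most electrophilic position of 3, whereas the reverse orientation would have to join two fully substituted carbons. Relative configuration: suprafacial addition to the ring double bond places H5 and the C10 methyl cis, so the cis fusion is fixed by the mechanism. Absolute configuration: C5 and C10 are created together and their sense is decided by the chiral cation, whose phenyl group cis to the bound quinone screens one face of the reacting double bond. Only enantioface selection is required, because the two methyl-bearing double bonds of 3 are exchanged by its twofold axis. The triisopropylsilyl group is retained because it resists protodesilylation by the strong acid and survives the next six steps, and the neutral work-up protects the base-labile C5 centre.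

**Step 3**
Reactants: 4 cis-fused enedione
Product: 5 cis-fused C6 allylic alcohol with the C9 enone intact (6-OH expected trans to H5)
Conditions: NaBH4, CeCl3·7H2O, MeOH–CH2Cl2, −78 °C; aq NH4Cl
Reagents that add atoms: none
Why: Luche reduction: the cerium-modified borohydride adds 1,2, and C6 (between a methine and a vinylic CH) is far more accessible than C9 (between quaternary C10 and the methyl-bearing C8). Hydride should enter from the convex face, but the new centre is removed later; low temperature and a near-neutral medium protect C5.

**Step 4**
Reactants: 5 C6 allylic alcohol
Product: 6 C6 acetate (γ-acetoxy enone)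
Conditions: Ac2O, pyridine, DMAP (cat.), CH2Cl2, 0 °C to rt
Reagents that add atoms: acetic anhydride, CC(=O)OC(C)=O
Why: Nucleophile-catalysed O-acylation of a secondary allylic alcohol; the stereocentres are untouched and C5 is no longer α to a carbonyl.

**Step 5**
Reactants: 6 C6 acetate
Product: 8 cis-fused C9 enone with C7=C8 and C6H2, via deconjugated ketone 7 (not isolated)
Conditions: SmI2 (2.5 equiv), THF–MeOH, −78 °C; then DBU (cat.), CH2Cl2, rt
Reagents that add atoms: none
Why: Reductive cleavage of a γ-acyloxy enone: two single-electron transfers to the C9 enone place negative charge at C7, acetate leaves from C6 and a samarium dienolate results, which is protonated mainly at C8 to give 7. The amidine base then moves the alkene into conjugation (trisubstituted C7=C8), and C5 and C10 are not involved.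

**Step 6**
Reactants: 8 C9 enone
Product: 9 C9 exo-methylene diene (C11=C9–C8=C7)
Conditions: Ph3PCH3Br, KOtBu, toluene, rt to 90 °C
Reagents that add atoms: methyltriphenylphosphonium bromide, C[P+](c1ccccc1)(c1ccccc1)c1ccccc1.[Br-]
Why: Wittig methylenation under the hot, salt-poor conditions used for hindered ketones; any γ-deprotonation is reversible and the silyl enol ether is inert to the ylide.

**Step 7**
Reactants: 9 exo-methylene diene
Product: 11 primary C11 alcohol with H9 cis to the C10 methyl, via alkylborane 10 (not isolated)
Conditions: 9-BBN, THF, 0 °C to rt; then NaOH, H2O2, H2O, 0 °C to rt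
Reagents that add atoms: hydrogen peroxide, OO (supplies the hydroxyl oxygen); 9-borabicyclo[3.3.1]nonane, B1C2CCCC1CCC2 (boron and its carbocycle are carried only by intermediate 10)
Why: Hydroboration–oxidation: the bulky borane places boron on the unhindered terminus C11 (the trisubstituted ring alkene and the hindered silyl enol ether react far more slowly) and oxidation proceeds with retention. C9 is set by substrate control: in the ring-B half-chair that keeps the CMe2 carbon C4 equatorial, C1 stands axial on the face of C9 opposite the angular methyl, while the methyl-side face carries only the axial H5. Hydrogen should therefore arrive cis to the angular methyl and leave C11 trans to it and equatorial.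

**Step 8**
Reactants: 11 primary C11 alcohol; 12 umbelliferone (7-hydroxycoumarin)
Product: 13 7-O-alkyl coumarin ether still carrying the C3 silyl enol ether
Conditions: PPh3, DIAD, THF, 0 °C to rt
Reagents that add atoms: none
Why: Mitsunobu etherification: the acidic phenol displaces the alkoxyphosphonium ion at primary C11 under neutral conditions, so no base can open the lactone or cause elimination towards C9; no stereocentre is involved.

**Step 9**
Reactants: 13 coumarin ether silyl enol ether
Product: 14 7-{[(1R,4aS,8aS)-2,5,5,8a-tetramethyl-6-oxo-1,4,4a,5,6,7,8,8a-octahydronaphthalen-1-yl]methoxy}-2H-chromen-2-one (target)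
Conditions: HF·pyridine, pyridine, THF, 0 °C to rt
Reagents that add atoms: none
Why: Fluoride-assisted protodesilylation of the silyl enol ether gives the C3 ketone by protonation at C2. C4 is quaternary, so no stereocentre adjoins the new carbonyl, and the buffered acid leaves the lactone, the aryl ether and the C7=C8 alkene alone.

## Compound list

1 | 4-methylpent-1-en-3-one | C=CC(=O)C(C)C | starting material
2 | 4-methyl-3-(triisopropylsilyloxy)penta-1,3-diene | C=CC(O[Si](C(C)C)(C(C)C)C(C)C)=C(C)C | intermediate
3 | 2,6-dimethyl-1,4-benzoquinone | CC1=CC(=O)C=C(C)C1=O | starting material
4 | (4aR,8aS)-2,5,5,8a-tetramethyl-6-(triisopropylsilyloxy)-4a,5,8,8a-tetrahydronaphthalene-1,4-dione (cis-fused) | CC1=CC(=O)[C@@H]2C(C)(C)C(O[Si](C(C)C)(C(C)C)C(C)C)=CC[C@]2(C)C1=O | intermediate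
5 | C6 allylic alcohol of 4, C9 enone intact, 6-OH trans to H5 | CC1=C[C@H](O)[C@@H]2C(C)(C)C(O[Si](C(C)C)(C(C)C)C(C)C)=CC[C@]2(C)C1=O | intermediate
6 | C6 acetate of 5 | CC1=C[C@H](OC(C)=O)[C@@H]2C(C)(C)C(O[Si](C(C)C)(C(C)C)C(C)C)=CC[C@]2(C)C1=O | intermediate
7 | deconjugated C9 ketone with C6=C7 and H at C8 (C8 epimers; not isolated) | CC1C=C[C@@H]2C(C)(C)C(O[Si](C(C)C)(C(C)C)C(C)C)=CC[C@]2(C)C1=O | intermediate
8 | cis-fused C9 enone (C7=C8, C6H2) | CC1=CC[C@@H]2C(C)(C)C(O[Si](C(C)C)(C(C)C)C(C)C)=CC[C@]2(C)C1=O | intermediate
9 | C9 exo-methylene diene | CC1=CC[C@@H]2C(C)(C)C(O[Si](C(C)C)(C(C)C)C(C)C)=CC[C@]2(C)C1=C | intermediate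
10 | B-(C11-alkyl)-9-borabicyclo[3.3.1]nonane (not isolated) | CC1=CC[C@@H]2C(C)(C)C(O[Si](C(C)C)(C(C)C)C(C)C)=CC[C@]2(C)[C@@H]1CB1C2CCCC1CCC2 | intermediate
11 | primary C11 alcohol, H9 cis to the C10 methyl and H5 | CC1=CC[C@@H]2C(C)(C)C(O[Si](C(C)C)(C(C)C)C(C)C)=CC[C@]2(C)[C@@H]1CO | intermediate
12 | umbelliferone (7-hydroxycoumarin) | O=c1ccc2ccc(O)cc2o1 | starting material
13 | 7-O-alkyl coumarin ether with C3 triisopropylsilyl enol ether | CC1=CC[C@@H]2C(C)(C)C(O[Si](C(C)C)(C(C)C)C(C)C)=CC[C@]2(C)[C@@H]1COc1ccc2ccc(=O)oc2c1 | intermediate
14 | 7-{[(1R,4aS,8aS)-2,5,5,8a-tetramethyl-6-oxo-1,4,4a,5,6,7,8,8a-octahydronaphthalen-1-yl]methoxy}-2H-chromen-2-one | CC1=CC[C@@H]2C(C)(C)C(=O)CC[C@]2(C)[C@@H]1COc1ccc2ccc(=O)oc2c1 | target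

## Step count and least certain steps

Total step count: 9. Longest linear sequence: 9 steps (1 to 14); 3 and 12 enter at steps 2 and 8.

**Step 2 (key step).**
- What may go wrong: the diene must reach the s-cis form against its (Z)-methyl, so cycloaddition may be slow. The catalyst normally binds the carbonyl flanked by C–H (C6), which activates C10 rather than C5, so the sterically enforced orientation is not the electronically assisted one. Low turnover, Mukaiyama–Michael addition without ring closure, acid-induced loss of the silyl group and leakage through a less organised complex with loss of enantioselectivity are the likely failures, together with epimerisation at C5 on work-up.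
- Fallback (racemic cycloaddition, then resolution): 2 and 3 are combined without a chiral catalyst (toluene, 80–110 °C or high pressure; if needed the AlBr3/AlMe3 promoter known for this diene class), where the intrinsic polarisation of the quinone and the steric demand agree. This gives 4 together with the enantiomeric adduct F1. Reduction as in step 3 gives 5 together with the enantiomeric alcohol F2. Lipase-mediated acetylation (vinyl acetate, immobilised Candida antarctica lipase B, MTBE) should, by the usual size rule for secondary carbinols, acylate the (6R)-antipode to the enantiomeric acetate F3 and leave 5, where the route is rejoined. If the enzyme preferred the other enantiomer, the ester formed would be 6 itself.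

**Step 7.**
- What may go wrong: insufficient facial discrimination at C9 if the ring-B conformer with axial angular methyl takes part, and competing hydroboration of the ring alkene or the enol ether on prolonged reaction.
- Fallback (carbon delivered by a suprafacial sigmatropic shift, controlled by an invertible C7 carbinol), setting out from 8 and returning at 11:
  - Nucleophilic epoxidation of 8 (tBuOOH, DBU) should occur trans to the C4 substituent of C5 and give the 7β,8β-epoxy ketone F4.
  - Wharton transposition (N2H4·H2O, AcOH cat., MeOH) gives the 7β-allylic alcohol F5 with C8=C9.
  - Mitsunobu inversion with 4-nitrobenzoic acid gives the 7α-ester F6, and K2CO3/MeOH the 7α-alcohol F7.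
  - KH and Bu3SnCH2I give the stannylmethyl ether F8, and n-BuLi at −78 °C triggers the Wittig–Still [2,3] rearrangement, which forms C9–C11 on the face of the C7–O bond and moves the alkene to C7=C8, giving 11.
  - Should the epoxidation take the other face, F7 would arise directly from the Wharton step and the inversion would be omitted.

**Step 3.**
- What may go wrong: hydride attack at C9 or conjugate reduction of the enedione, and methoxide-induced epimerisation at C5 before C6 is reduced.
- Fallback (deoxygenation through a hydrazone, no hydride at carbonyl oxygen), setting out from 4 and returning at 7: condensation of the less hindered C6 carbonyl with TsNHNH2 (THF, rt, no base) gives the C6 tosylhydrazone F9. Catecholborane followed by NaOAc·3H2O reduces the C=N bond, expels sulfinate and lets the allylic diazene lose N2 with hydrogen transfer to C8. This gives 7, which the DBU treatment of step 5 converts into 8; steps 3–5 are thus replaced.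

**Step 5.**
- What may go wrong: over-reduction of the product enone by excess reductant, ketyl dimerisation, or incomplete return of the alkene into conjugation.
- Fallback (two-electron palladium chemistry instead of electron transfer), setting out from 6 and returning at 8: hydrogenolysis of the allylic acetate with Pd(PPh3)4 and HCO2NH4 in dioxane at 80 °C proceeds through a π-allyl complex spanning C6–C8. Hydride delivery at either end gives 8 or 7, and DBU converges both on 8. This fallback makes no compound outside the list (entry F0).

**Step 6.**
- What may go wrong: γ-deprotonation at C6 in place of addition, and slow attack at a carbonyl flanked by a quaternary carbon.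
- Fallback (Peterson olefination), setting out from 8 and returning at 9: the less basic, more nucleophilic Me3SiCH2Li–CeCl3 reagent (THF, −78 °C) adds to C9 to give the β-hydroxysilane F10, and KH in THF effects syn-elimination to 9.

## Further compounds

F1 | step 2 | enantiomer of 4 (formed beside 4 in the racemic cycloaddition) | CC1=CC(=O)[C@H]2C(C)(C)C(O[Si](C(C)C)(C(C)C)C(C)C)=CC[C@@]2(C)C1=O
F2 | step 2 | enantiomer of 5 | CC1=C[C@@H](O)[C@H]2C(C)(C)C(O[Si](C(C)C)(C(C)C)C(C)C)=CC[C@@]2(C)C1=O
F3 | step 2 | enantiomer of 6 (acetate of the antipodal alcohol) | CC1=C[C@@H](OC(C)=O)[C@H]2C(C)(C)C(O[Si](C(C)C)(C(C)C)C(C)C)=CC[C@@]2(C)C1=O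
F4 | step 7 | 7β,8β-epoxy C9 ketone from 8 | C[C@]12O[C@H]1C[C@@H]3C(C)(C)C(O[Si](C(C)C)(C(C)C)C(C)C)=CC[C@]3(C)C2=O
F5 | step 7 | 7β-allylic alcohol with C8=C9 | O[C@H]1C[C@@H]2C(C)(C)C(O[Si](C(C)C)(C(C)C)C(C)C)=CC[C@]2(C)C=C1C
F6 | step 7 | 7α 4-nitrobenzoate | O=C(O[C@@H]1C[C@@H]2C(C)(C)C(O[Si](C(C)C)(C(C)C)C(C)C)=CC[C@]2(C)C=C1C)c1ccc(cc1)[N+](=O)[O-]
F7 | step 7 | 7α-allylic alcohol with C8=C9 | O[C@@H]1C[C@@H]2C(C)(C)C(O[Si](C(C)C)(C(C)C)C(C)C)=CC[C@]2(C)C=C1C
F8 | step 7 | 7α (tributylstannyl)methyl ether | CCCC[Sn](CCCC)(CCCC)CO[C@@H]1C[C@@H]2C(C)(C)C(O[Si](C(C)C)(C(C)C)C(C)C)=CC[C@]2(C)C=C1C
F9 | step 3 | C6 tosylhydrazone of 4 | CC1=CC(=NNS(=O)(=O)c3ccc(C)cc3)[C@@H]2C(C)(C)C(O[Si](C(C)C)(C(C)C)C(C)C)=CC[C@]2(C)C1=O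
F0 | step 5 | none | none
F10 | step 6 | C9 β-hydroxysilane (C9 carbinol configuration immaterial) | CC1=CC[C@@H]2C(C)(C)C(O[Si](C(C)C)(C(C)C)C(C)C)=CC[C@]2(C)C1(O)C[Si](C)(C)C
A1 | alternative 1 | 6-(tert-butyldimethylsilyloxy)-5,5-dimethyl-4,4a,5,6,7,8-hexahydronaphthalen-2(3H)-one (C8 enone, C9=C10) | O=C1CC[C@@H]2C(C)(C)[C@H](O[Si](C)(C)C(C)(C)C)CCC2=C1
A2 | alternative 1 | cis-fused C8 ketone with C10 methyl and C9 hydroxymethyl | O=C1CC[C@@H]2C(C)(C)[C@H](O[Si](C)(C)C(C)(C)C)CC[C@]2(C)[C@@H]1CO
A3 | alternative 2 | 4-methyl-4-[4-methyl-3-(tert-butyldimethylsilyloxy)pent-3-enyl]cyclohexa-2,5-dienone | CC(C)=C(O[Si](C)(C)C(C)(C)C)CCC1(C)C=CC(=O)C=C1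
A4 | alternative 2 | cis-fused C3 ketone with C7 enone (C8=C9) | O=C1C[C@@H]2C(C)(C)C(=O)CC[C@]2(C)C=C1
A5 | alternative 3 | (E)-2-(tert-butyldimethylsilyloxy)-3-methyl-5-(4-methoxybenzyloxy)penta-1,3-diene | C=C(O[Si](C)(C)C(C)(C)C)/C(C)=C/COCc1ccc(OC)cc1
A6 | alternative 3 | 3-methoxy-4,4,6-trimethylcyclohexa-2,5-dien-1-one | COC1=CC(=O)C(C)=CC1(C)C
A7 | alternative 3 | cis-fused adduct with C7 silyl enol ether and ring-A vinylogous ester | CC1=C(O[Si](C)(C)C(C)(C)C)C[C@@H]2C(C)(C)C(OC)=CC(=O)[C@]2(C)[C@@H]1COCc1ccc(OC)cc1
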